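**Retrosynthetic overview**
- Ring C is the only ring made (rings A and B are bought as arenes) and closes last: the O1–C2 bond forms by a catalyst-controlled 6-endo intramolecular oxa-Michael addition of the 2'-hydroxychalcone, setting C2 as (S).
- Chalcone: the aryl–C(=O) bond comes from an ortho-lithiated, lavandulylated phloroglucinol ether and a cinnamoyl Weinreb amide (B-ring fragment from 4-hydroxybenzaldehyde).
- Ar–CH2 bond: the aryllithium formed between two OMOM groups displaces (S)-lavandulyl triflate (SN2).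
- Lavandulyl stereocentre: Evans deconjugative α-prenylation of an N-senecioyl oxazolidinone, then reductive removal of the auxiliary.
- Three fragments (4 + 2 + 3 steps), two fragment couplings, global MOM removal, ring closure.

Assumption: the 9-amino(9-deoxy)epi-quinidine-derived thiourea is taken to be the pseudoenantiomer that gives the (2S) ring closure; if a trial shows the opposite sense, the epi-quinine-derived pseudoenantiomer is used in the same step.

**Route**

Step 1
Reactants: 1 (4S)-4-benzyl-1,3-oxazolidin-2-one; 2 3-methylbut-2-enoyl chloride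
Product: 4 (4S)-4-benzyl-3-(3-methylbut-2-enoyl)-1,3-oxazolidin-2-one, via N-lithio oxazolidinone 3 (not isolated)
Conditions: n-BuLi, THF, −78 °C; then 2, −78 → 0 °C
Reagents that add atoms: none
Why: N-acylation of the lithiated Evans auxiliary by the acid chloride (nucleophilic acyl substitution) installs the chiral controller; no stereocentre is formed.

Step 2
Reactants: 4 (4S)-4-benzyl-3-(3-methylbut-2-enoyl)-1,3-oxazolidin-2-one; 5 1-bromo-3-methylbut-2-ene (prenyl bromide)
Product: 7 (4S)-4-benzyl-3-[(2S)-5-methyl-2-(prop-1-en-2-yl)hex-4-enoyl]-1,3-oxazolidin-2-one, via sodium dienolate 6 (not isolated)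
Conditions: NaHMDS, THF, −78 °C; then 5, −78 → −40 °C
Reagents that add atoms: none
Why: Evans deconjugative α-alkylation: γ-deprotonation gives the chelated (Z)-dienolate, which is prenylated at the α-carbon on the face opposite the C4 benzyl group, setting the future lavandulyl stereocentre (2S here) and moving the alkene into the isopropenyl position.

Step 3
Reactants: 7 (4S)-4-benzyl-3-[(2S)-5-methyl-2-(prop-1-en-2-yl)hex-4-enoyl]-1,3-oxazolidin-2-one
Product: 8 (2S)-5-methyl-2-(prop-1-en-2-yl)hex-4-en-1-ol [(S)-lavandulol]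
Conditions: LiBH4, H2O (1 equiv), Et2O, 0 °C
Reagents that add atoms: none
Why: Hydride reduction of the imide (reductive auxiliary cleavage) gives the primary alcohol without epimerising the α-centre or touching the alkenes, and returns the auxiliary.

Step 4
Reactants: 8 (2S)-5-methyl-2-(prop-1-en-2-yl)hex-4-en-1-ol
Product: 9 (2S)-5-methyl-2-(prop-1-en-2-yl)hex-4-en-1-yl trifluoromethanesulfonate
Conditions: Tf2O, 2,6-lutidine, CH2Cl2, −78 °C; cold work-up, used at once
Reagents that add atoms: trifluoromethanesulfonic anhydride (Tf2O), O=S(=O)(OS(=O)(=O)C(F)(F)F)C(F)(F)F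
Why: O-sulfonylation with a hindered base makes the β-branched primary carbon reactive enough for SN2 by an aryllithium at −78 °C; the stereocentre is not involved.

Step 5
Reactants: 10 benzene-1,3,5-triol (phloroglucinol)
Product: 11 5-methoxybenzene-1,3-diol
Conditions: MeOH, dry HCl, 60 °C, stopped at partial conversion; chromatography
Reagents that add atoms: methanol, CO
Why: Acid-catalysed etherification through the keto tautomer of phloroglucinol (addition–elimination) gives the mono-methyl ether, separated from the diether and recovered triol.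

Step 6
Reactants: 11 5-methoxybenzene-1,3-diol
Product: 12 1-methoxy-3,5-bis(methoxymethoxy)benzene
Conditions: MOMCl, i-Pr2NEt, CH2Cl2, 0 °C → rt
Reagents that add atoms: chloromethyl methyl ether (MOMCl), COCCl
Why: O-alkylation of both phenols (Williamson-type acetal formation) gives MOM ethers that protect and later direct ortho-lithiation.

Step 7
Reactants: 12 1-methoxy-3,5-bis(methoxymethoxy)benzene (1.6 equiv); 9 (2S)-5-methyl-2-(prop-1-en-2-yl)hex-4-en-1-yl trifluoromethanesulfonate
Product: 14 5-methoxy-1,3-bis(methoxymethoxy)-2-[(2R)-5-methyl-2-(prop-1-en-2-yl)hex-4-en-1-yl]benzene, via aryllithium 13 (not isolated)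
Conditions: n-BuLi, THF, 0 °C; then 9, Et2O, −78 → −20 °C
Reagents that add atoms: none
Why: Directed ortho-metalation occurs at the position flanked by the two OMOM groups and the aryllithium displaces the primary triflate by SN2 at CH2, so the adjacent stereocentre is untouched (S → R is only a change in CIP priorities).

Step 8
Reactants: 15 4-hydroxybenzaldehyde
Product: 16 4-(methoxymethoxy)benzaldehyde
Conditions: MOMCl, i-Pr2NEt, CH2Cl2, 0 °C → rt
Reagents that add atoms: chloromethyl methyl ether (MOMCl), COCCl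
Why: Phenol O-alkylation to the MOM ether protects the acidic OH against the later organolithium step.

Step 9
Reactants: 16 4-(methoxymethoxy)benzaldehyde; 17 triethyl phosphonoacetate
Product: 19 ethyl (2E)-3-[4-(methoxymethoxy)phenyl]prop-2-enoate, via sodium phosphonoacetate carbanion 18 (not isolated)
Conditions: NaH, THF, 0 °C → rt
Reagents that add atoms: none
Why: Horner–Wadsworth–Emmons olefination with a stabilised phosphonate gives the (E)-cinnamate selectively.

Step 10
Reactants: 19 ethyl (2E)-3-[4-(methoxymethoxy)phenyl]prop-2-enoate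
Product: 20 (2E)-N-methoxy-N-methyl-3-[4-(methoxymethoxy)phenyl]prop-2-enamide
Conditions: MeNH(OMe)·HCl, i-PrMgCl, THF, −20 °C
Reagents that add atoms: N,O-dimethylhydroxylamine hydrochloride, CNOC.Cl
Why: Aminolysis of the ester by the magnesium amide formed in situ (nucleophilic acyl substitution) gives the Weinreb amide with the (E)-alkene intact.

Step 11
Reactants: 14 5-methoxy-1,3-bis(methoxymethoxy)-2-[(2R)-5-methyl-2-(prop-1-en-2-yl)hex-4-en-1-yl]benzene; 20 (2E)-N-methoxy-N-methyl-3-[4-(methoxymethoxy)phenyl]prop-2-enamide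
Product: 23 (2E)-1-{6-methoxy-2,4-bis(methoxymethoxy)-3-[(2R)-5-methyl-2-(prop-1-en-2-yl)hex-4-en-1-yl]phenyl}-3-[4-(methoxymethoxy)phenyl]prop-2-en-1-one, via aryllithium 21 (not isolated), via lithium hemiaminal alkoxide 22 (not isolated)
Conditions: n-BuLi, TMEDA, THF, −20 → 0 °C; then 20, −78 → 0 °C; pH 7 buffer
Reagents that add atoms: none
Why: A second directed ortho-metalation (the two remaining ring positions are equivalent, each between OMOM and OMe) followed by Weinreb ketone synthesis (1,2-addition, chelated tetrahedral intermediate, no over-addition) gives the chalcone in one operation.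

Step 12
Reactants: 23 tris-MOM chalcone (name as in step 11)
Product: 24 (2E)-1-{2,4-dihydroxy-6-methoxy-3-[(2R)-5-methyl-2-(prop-1-en-2-yl)hex-4-en-1-yl]phenyl}-3-(4-hydroxyphenyl)prop-2-en-1-one
Conditions: HCl (1.25 M in MeOH), 30–35 °C, TLC control
Reagents that add atoms: none
Why: Acid-catalysed acetal exchange with methanol removes all three MOM groups under conditions mild enough to spare the two alkenes and leave the 6'-methoxy chalcone largely uncyclised.

Step 13
Reactants: 24 (2E)-1-{2,4-dihydroxy-6-methoxy-3-[(2R)-5-methyl-2-(prop-1-en-2-yl)hex-4-en-1-yl]phenyl}-3-(4-hydroxyphenyl)prop-2-en-1-one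
Product: 25 kushenol U, (2S)-7-hydroxy-2-(4-hydroxyphenyl)-5-methoxy-8-[(2R)-5-methyl-2-(prop-1-en-2-yl)hex-4-en-1-yl]-2,3-dihydro-4H-chromen-4-one
Conditions: epi-quinidine-derived 3,5-bis(trifluoromethyl)phenyl thiourea (15 mol %), toluene/THF 9:1, 25 °C, to about 80% conversion; recovered 24 recycled; minor (2R)-epimer removed by preparative HPLC
Reagents that add atoms: none
Why: Asymmetric intramolecular oxa-Michael addition (6-endo): the thiourea binds the enone carbonyl and the quinuclidine delivers the only ortho-OH (2'-OH) to one face of the β-carbon, so C2 (S) is set by the catalyst, the remote lavandulyl centre having no influence.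

**Compound list**

1 | (4S)-4-benzyl-1,3-oxazolidin-2-one | O=C1N[C@@H](Cc2ccccc2)CO1 | starting material
2 | 3-methylbut-2-enoyl chloride | CC(C)=CC(=O)Cl | starting material
3 | N-lithio-(4S)-4-benzyl-1,3-oxazolidin-2-one | [Li]N1[C@@H](Cc2ccccc2)COC1=O | intermediate (not isolated)
4 | (4S)-4-benzyl-3-(3-methylbut-2-enoyl)-1,3-oxazolidin-2-one | CC(C)=CC(=O)N1[C@@H](Cc2ccccc2)COC1=O | intermediate
5 | 1-bromo-3-methylbut-2-ene | CC(C)=CCBr | starting material
6 | sodium (Z)-dienolate of 4 | C=C(C)/C=C(\[O-])N1[C@@H](Cc2ccccc2)COC1=O.[Na+] | intermediate (not isolated)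
7 | (4S)-4-benzyl-3-[(2S)-5-methyl-2-(prop-1-en-2-yl)hex-4-enoyl]-1,3-oxazolidin-2-one | C=C(C)[C@H](CC=C(C)C)C(=O)N1[C@@H](Cc2ccccc2)COC1=O | intermediate
8 | (2S)-5-methyl-2-(prop-1-en-2-yl)hex-4-en-1-ol, (S)-lavandulol | C=C(C)[C@H](CC=C(C)C)CO | intermediate
9 | (2S)-5-methyl-2-(prop-1-en-2-yl)hex-4-en-1-yl trifluoromethanesulfonate | C=C(C)[C@H](CC=C(C)C)COS(=O)(=O)C(F)(F)F | intermediate
10 | benzene-1,3,5-triol | Oc1cc(O)cc(O)c1 | starting material
11 | 5-methoxybenzene-1,3-diol | COc1cc(O)cc(O)c1 | intermediate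
12 | 1-methoxy-3,5-bis(methoxymethoxy)benzene | COCOc1cc(OC)cc(OCOC)c1 | intermediate
13 | [4-methoxy-2,6-bis(methoxymethoxy)phenyl]lithium | [Li]c1c(OCOC)cc(OC)cc1OCOC | intermediate (not isolated)
14 | 5-methoxy-1,3-bis(methoxymethoxy)-2-[(2R)-5-methyl-2-(prop-1-en-2-yl)hex-4-en-1-yl]benzene | C=C(C)[C@H](CC=C(C)C)Cc1c(OCOC)cc(OC)cc1OCOC | intermediate
15 | 4-hydroxybenzaldehyde | O=Cc1ccc(O)cc1 | starting material
16 | 4-(methoxymethoxy)benzaldehyde | COCOc1ccc(C=O)cc1 | intermediate
17 | triethyl phosphonoacetate | CCOC(=O)CP(=O)(OCC)OCC | starting material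
18 | sodium salt of triethyl phosphonoacetate (carbanion) | CCOC(=O)[CH-]P(=O)(OCC)OCC.[Na+] | intermediate (not isolated)
19 | ethyl (2E)-3-[4-(methoxymethoxy)phenyl]prop-2-enoate | CCOC(=O)/C=C/c1ccc(OCOC)cc1 | intermediate
20 | (2E)-N-methoxy-N-methyl-3-[4-(methoxymethoxy)phenyl]prop-2-enamide | CON(C)C(=O)/C=C/c1ccc(OCOC)cc1 | intermediate
21 | {6-methoxy-2,4-bis(methoxymethoxy)-3-[(2R)-5-methyl-2-(prop-1-en-2-yl)hex-4-en-1-yl]phenyl}lithium | C=C(C)[C@H](CC=C(C)C)Cc1c(OCOC)cc(OC)c([Li])c1OCOC | intermediate (not isolated)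
22 | lithium alkoxide of the N-methoxy-N-methyl hemiaminal from 21 and 20 (mixture at the carbinol carbon) | C=C(C)[C@H](CC=C(C)C)Cc1c(OCOC)cc(OC)c(C(O[Li])(/C=C/c2ccc(OCOC)cc2)N(C)OC)c1OCOC | intermediate (not isolated)
23 | (2E)-1-{6-methoxy-2,4-bis(methoxymethoxy)-3-[(2R)-5-methyl-2-(prop-1-en-2-yl)hex-4-en-1-yl]phenyl}-3-[4-(methoxymethoxy)phenyl]prop-2-en-1-one | C=C(C)[C@H](CC=C(C)C)Cc1c(OCOC)cc(OC)c(C(=O)/C=C/c2ccc(OCOC)cc2)c1OCOC | intermediate
24 | (2E)-1-{2,4-dihydroxy-6-methoxy-3-[(2R)-5-methyl-2-(prop-1-en-2-yl)hex-4-en-1-yl]phenyl}-3-(4-hydroxyphenyl)prop-2-en-1-one | C=C(C)[C@H](CC=C(C)C)Cc1c(O)cc(OC)c(C(=O)/C=C/c2ccc(O)cc2)c1O | intermediate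
25 | kushenol U, (2S)-7-hydroxy-2-(4-hydroxyphenyl)-5-methoxy-8-[(2R)-5-methyl-2-(prop-1-en-2-yl)hex-4-en-1-yl]-2,3-dihydro-4H-chromen-4-one | C=C(C)[C@H](CC=C(C)C)Cc1c(O)cc(OC)c2c1O[C@H](c1ccc(O)cc1)CC2=O | target

**Step count**

Total: 13 steps. Longest linear sequence: 8 steps (1 → 2 → 3 → 4 → 7 → 11 → 12 → 13). The arene branch (steps 5, 6) joins at step 7 and the cinnamoyl branch (steps 8, 9, 10) joins at step 11.

**Steps most likely to fail, with fallbacks**

Step 7 (aryl–alkyl coupling). The risks are E2 or decomposition of the β-branched homoallylic triflate, and incomplete regiocontrol of the lithiation (between the two OMOM groups versus between OMOM and OMe). The fallback sets out from 8 and 12 and comes back at 14, using a reversed-polarity B-alkyl Suzuki–Miyaura coupling. Alcohol 8 is converted with I2, PPh3 and imidazole (CH2Cl2, 0 °C) into (2S)-1-iodo-5-methyl-2-(prop-1-en-2-yl)hex-4-ene F1. Arene 12 is lithiated as before to 13 and quenched with I2 to give 2-iodo-5-methoxy-1,3-bis(methoxymethoxy)benzene F2, which is recrystallised so that any regioisomer is removed at this cheap stage. F1 is treated with t-BuLi (2.1 equiv, Et2O, −78 °C) to give [(2S)-5-methyl-2-(prop-1-en-2-yl)hex-4-en-1-yl]lithium F3. This is trapped with B-methoxy-9-BBN as lithium B-methoxy-B-[(2S)-5-methyl-2-(prop-1-en-2-yl)hex-4-en-1-yl]-9-borabicyclo[3.3.1]nonan-9-uide F4. F4 is coupled with F2 (Pd(OAc)2/SPhos, aq K3PO4, THF/DMF, 40 °C) to give 14.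

Step 11 (hindered aryllithium with the cinnamoyl Weinreb amide). The risks are conjugate addition and loss of the N-methoxy group by base-induced elimination. The fallback sets out from 14 and comes back at 23, building the enone by a Claisen–Schmidt aldol condensation. 14 is lithiated to 21 and acetylated with the small, non-conjugated N-methoxy-N-methylacetamide to give 1-{6-methoxy-2,4-bis(methoxymethoxy)-3-[(2R)-5-methyl-2-(prop-1-en-2-yl)hex-4-en-1-yl]phenyl}ethan-1-one F5. F5 is condensed with aldehyde 16 (KOH, EtOH/H2O, rt) to give 23.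

Step 13 (asymmetric ring closure). The risks are modest catalyst control with a free polyphenolic chalcone and erosion by retro-oxa-Michael. The fallback sets out from 24 and comes back at 25, replacing catalyst control by thermodynamic closure, separation and recycling. 24 is cyclised with NaOAc in refluxing EtOH to a roughly 1:1 mixture of 25 and (2R)-7-hydroxy-2-(4-hydroxyphenyl)-5-methoxy-8-[(2R)-5-methyl-2-(prop-1-en-2-yl)hex-4-en-1-yl]-2,3-dihydro-4H-chromen-4-one F6. The two are separated by preparative HPLC on a chiral stationary phase. F6 is reopened to 24 with aqueous KOH/EtOH (retro-oxa-Michael) and resubmitted until the material is converted into 25.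

**Further compounds**

F1 | step 7 | (2S)-1-iodo-5-methyl-2-(prop-1-en-2-yl)hex-4-ene | C=C(C)[C@H](CC=C(C)C)CI
F2 | step 7 | 2-iodo-5-methoxy-1,3-bis(methoxymethoxy)benzene | COCOc1cc(OC)cc(OCOC)c1I
F3 | step 7 | [(2S)-5-methyl-2-(prop-1-en-2-yl)hex-4-en-1-yl]lithium | C=C(C)[C@H](CC=C(C)C)C[Li]
F4 | step 7 | lithium B-methoxy-B-[(2S)-5-methyl-2-(prop-1-en-2-yl)hex-4-en-1-yl]-9-borabicyclo[3.3.1]nonan-9-uide | C=C(C)[C@H](CC=C(C)C)C[B-]1(OC)C2CCCC1CCC2.[Li+]
F5 | step 11 | 1-{6-methoxy-2,4-bis(methoxymethoxy)-3-[(2R)-5-methyl-2-(prop-1-en-2-yl)hex-4-en-1-yl]phenyl}ethan-1-one | C=C(C)[C@H](CC=C(C)C)Cc1c(OCOC)cc(OC)c(C(C)=O)c1OCOC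
F6 | step 13 | (2R)-7-hydroxy-2-(4-hydroxyphenyl)-5-methoxy-8-[(2R)-5-methyl-2-(prop-1-en-2-yl)hex-4-en-1-yl]-2,3-dihydro-4H-chromen-4-one | C=C(C)[C@H](CC=C(C)C)Cc1c(O)cc(OC)c2c1O[C@@H](c1ccc(O)cc1)CC2=O
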